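**Plan**

1. Retrosynthesis first cuts the aryl ester (depside) C–O bond, giving a ring A acid and a ring B phenol. Both carry the same 2,4-dioxygenated 6-propylbenzoate pattern and are traced to one resorcylate.
2. In that resorcylate the ester-bearing C1 sits between oxygenated C2 and propyl-bearing C6, so the ring is cut at C1–C6 and C2–C3. C1 is then a malonate carbon, C2 a malonate carbonyl, C3 the methyl group and C6 the beta carbon of a propyl enone.
3. Forward: dimethyl malonate 1 and (E)-hept-3-en-2-one 2 are annulated (through 3 and 4) to carbocycle 5, which bromine aromatises (through 6) to methyl 2,4-dihydroxy-6-propylbenzoate 7. This is the only ring-forming event and it serves both rings.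
4. One portion of 7 is 4-O-benzylated, 2-O-methylated and hydrogenolysed (8, 9) to the ring B phenol 10. Another portion is dibenzylated and saponified (11, 12) to the ring A acid 13.
5. Esterification of 13 with 10 (through 14) gives the protected depside 15, and hydrogenolysis gives the target 16.
6. Stereochemistry: the target has no stereocentre. The one sp3 centre made in the annulation (C6 of 5, racemic) is erased on aromatisation.

Key step: step 1

Assumption: (E)-hept-3-en-2-one is taken as a purchasable material; compound 5 is a freely tautomerising 2,4-dioxo ester, drawn as its ester-conjugated enol, racemic at C6 with one enantiomer drawn.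

**Route**

Step 1
Reactants: 1 dimethyl malonate; 2 (E)-hept-3-en-2-one
Product: 5 methyl 2-hydroxy-4-oxo-6-propylcyclohex-1-ene-1-carboxylate (racemic), via Michael adduct 3 (not isolated), via sodium enolate 4 (not isolated)
Conditions: NaOMe (1.1 equiv), MeOH, reflux; then cold 1 M HCl to pH 2–3
Reagents that add atoms: none
Why: Sodium dimethyl malonate adds to the beta carbon of enone 2 (Michael addition), forming the C1–C6 bond and giving adduct 3, after which proton transfer generates the methyl-side ketone enolate, which attacks one malonate ester carbonyl and expels methoxide (intramolecular Claisen, Dieckmann-type condensation) to form the C2–C3 bond. The closest known reaction type is the classical malonate–enone Michael–Claisen annulation that gives 6-alkyl-2,4-dioxocyclohexanecarboxylates, the precursors of 5-alkylresorcinols and their carboxylates. The six-membered carbocycle closes in a 6-(enolendo)-exo-trig mode, and the closure is pulled forward by irreversible deprotonation to the vinylogous carboxylate 4, which acidification converts into 5. The only lasting new stereocentre, C6, forms racemic with no controlling element, which is acceptable because step 2 destroys it; the C1 centre of 4 is epimerisable and also vanishes. The selectivity needed is regiochemical: only the methyl-side enolate can reach an ester carbonyl through a six-membered transition state (the internal enolate would close a four-membered ring), so propyl must end up next to the ester-bearing carbon, and methoxide in methanol matches the methyl esters so that transesterification is not an issue.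

Step 2
Reactants: 5 methyl 2-hydroxy-4-oxo-6-propylcyclohex-1-ene-1-carboxylate
Product: 7 methyl 2,4-dihydroxy-6-propylbenzoate, via bromo dione 6 (not isolated)
Conditions: Br2 (1.0 equiv), DMF, 0 °C, then 70 °C
Reagents that add atoms: none
Why: The dione enol is brominated at C3 to give 6, whose dienol loses HBr by 1,4-elimination (hydrogen from C6, bromide from C3) and tautomerises to the resorcylate, the established halogenation–dehydrohalogenation aromatisation of dihydroresorcylates, while one equivalent of bromine and moderate heating should spare the ring from further bromination and the ester from cleavage.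

Step 3
Reactants: 7 methyl 2,4-dihydroxy-6-propylbenzoate
Product: 8 methyl 4-(benzyloxy)-2-hydroxy-6-propylbenzoate
Conditions: BnBr (1.05 equiv), K2CO3, acetone, reflux
Reagents that add atoms: benzyl bromide, BrCc1ccccc1
Why: Williamson ether synthesis that should be selective for O4 because the 2-hydroxyl is held in a hydrogen bond to the ester carbonyl and is both less acidic and less nucleophilic, as is usual for 2,4-dihydroxybenzoates.

Step 4
Reactants: 8 methyl 4-(benzyloxy)-2-hydroxy-6-propylbenzoate
Product: 9 methyl 4-(benzyloxy)-2-methoxy-6-propylbenzoate
Conditions: MeI (3 equiv), K2CO3, DMF, 50 °C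
Reagents that add atoms: iodomethane, CI
Why: Williamson O-methylation in which the polar aprotic solvent and excess iodomethane overcome the hydrogen bond of the remaining ortho phenol, while the methyl ester and the benzyl ether are inert to carbonate.

Step 5
Reactants: 9 methyl 4-(benzyloxy)-2-methoxy-6-propylbenzoate
Product: 10 methyl 4-hydroxy-2-methoxy-6-propylbenzoate
Conditions: H2 (1 atm), 10% Pd/C, EtOAc, rt
Reagents that add atoms: none
Why: Catalytic hydrogenolysis cleaves the benzylic C–O bond of the aryl benzyl ether and leaves the methyl ether, the methyl ester and the arene untouched.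

Step 6
Reactants: 7 methyl 2,4-dihydroxy-6-propylbenzoate
Product: 11 methyl 2,4-bis(benzyloxy)-6-propylbenzoate
Conditions: BnBr (2.5 equiv), K2CO3, DMF, 70 °C
Reagents that add atoms: benzyl bromide, BrCc1ccccc1
Why: Exhaustive Williamson etherification in which excess halide, DMF and heat force the hydrogen-bonded 2-hydroxyl to react after the 4-hydroxyl.

Step 7
Reactants: 11 methyl 2,4-bis(benzyloxy)-6-propylbenzoate
Product: 13 2,4-bis(benzyloxy)-6-propylbenzoic acid, via potassium carboxylate 12 (not isolated)
Conditions: KOH (10 equiv), DMSO–H2O 4:1, 90 °C; then 1 M HCl, 0 °C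
Reagents that add atoms: potassium hydroxide, [K+].[OH-]
Why: Saponification (acyl substitution by hydroxide) of the di-ortho-substituted methyl ester, for which poorly solvated hydroxide in hot aqueous DMSO is the usual remedy, the benzyl ethers being stable to base and the cold acidification avoiding decarboxylation of the electron-rich acid.

Step 8
Reactants: 13 2,4-bis(benzyloxy)-6-propylbenzoic acid; 10 methyl 4-hydroxy-2-methoxy-6-propylbenzoate
Product: 15 methyl 4-{[2,4-bis(benzyloxy)-6-propylbenzoyl]oxy}-2-methoxy-6-propylbenzoate, via mixed anhydride 14 (not isolated)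
Conditions: (CF3CO)2O (2 equiv), toluene, rt
Reagents that add atoms: none
Why: Trifluoroacetic anhydride converts the electron-rich hindered acid into mixed anhydride 14, which acylates the phenol through its acylium-like aroyl carbonyl, the standard mixed-anhydride esterification for depsides from O-benzylated acids, while any aryl trifluoroacetate formed from 10 is labile and reverts to the phenol.

Step 9
Reactants: 15 methyl 4-{[2,4-bis(benzyloxy)-6-propylbenzoyl]oxy}-2-methoxy-6-propylbenzoate
Product: 16 methyl 4-[(2,4-dihydroxy-6-propylbenzoyl)oxy]-2-methoxy-6-propylbenzoate (target CNP0177078.0)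
Conditions: H2 (1 atm), 10% Pd/C, EtOAc, rt
Reagents that add atoms: none
Why: Neutral catalytic hydrogenolysis removes both benzyl ethers without touching the aryl ester, the methyl ester or the methyl ether, and the freed ortho hydroxyl then stabilises the depside ester by hydrogen bonding.

**Compound list**

1 | dimethyl malonate | COC(=O)CC(=O)OC | starting material
2 | (E)-hept-3-en-2-one | CCC/C=C/C(C)=O | starting material
3 | dimethyl 2-(2-oxoheptan-4-yl)malonate (Michael adduct; racemic, one enantiomer drawn) | CCC[C@@H](CC(C)=O)C(C(=O)OC)C(=O)OC | intermediate (not isolated)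
4 | sodium 6-(methoxycarbonyl)-3-oxo-5-propylcyclohex-1-en-1-olate (racemic, trans expected, one enantiomer drawn) | CCC[C@H]1CC(=O)C=C([O-])[C@@H]1C(=O)OC.[Na+] | intermediate (not isolated)
5 | methyl 2-hydroxy-4-oxo-6-propylcyclohex-1-ene-1-carboxylate (racemic, one enantiomer drawn) | CCC[C@H]1CC(=O)CC(O)=C1C(=O)OC | intermediate
6 | methyl 3-bromo-2-hydroxy-4-oxo-6-propylcyclohex-1-ene-1-carboxylate (racemic at C6, mixture of C3 epimers, C3 left undefined) | CCC[C@H]1CC(=O)C(Br)C(O)=C1C(=O)OC | intermediate (not isolated)
7 | methyl 2,4-dihydroxy-6-propylbenzoate | CCCc1cc(O)cc(O)c1C(=O)OC | intermediate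
8 | methyl 4-(benzyloxy)-2-hydroxy-6-propylbenzoate | CCCc1cc(OCc2ccccc2)cc(O)c1C(=O)OC | intermediate
9 | methyl 4-(benzyloxy)-2-methoxy-6-propylbenzoate | CCCc1cc(OCc2ccccc2)cc(OC)c1C(=O)OC | intermediate
10 | methyl 4-hydroxy-2-methoxy-6-propylbenzoate | CCCc1cc(O)cc(OC)c1C(=O)OC | intermediate
11 | methyl 2,4-bis(benzyloxy)-6-propylbenzoate | CCCc1cc(OCc2ccccc2)cc(OCc2ccccc2)c1C(=O)OC | intermediate
12 | potassium 2,4-bis(benzyloxy)-6-propylbenzoate | CCCc1cc(OCc2ccccc2)cc(OCc2ccccc2)c1C(=O)[O-].[K+] | intermediate (not isolated)
13 | 2,4-bis(benzyloxy)-6-propylbenzoic acid | CCCc1cc(OCc2ccccc2)cc(OCc2ccccc2)c1C(=O)O | intermediate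
14 | 2,4-bis(benzyloxy)-6-propylbenzoic trifluoroacetic anhydride | CCCc1cc(OCc2ccccc2)cc(OCc2ccccc2)c1C(=O)OC(=O)C(F)(F)F | intermediate (not isolated)
15 | methyl 4-{[2,4-bis(benzyloxy)-6-propylbenzoyl]oxy}-2-methoxy-6-propylbenzoate | CCCc1cc(OCc2ccccc2)cc(OCc2ccccc2)c1C(=O)Oc1cc(CCC)c(C(=O)OC)c(OC)c1 | intermediate
16 | methyl 4-[(2,4-dihydroxy-6-propylbenzoyl)oxy]-2-methoxy-6-propylbenzoate | CCCc1cc(O)cc(O)c1C(=O)Oc1cc(CCC)c(C(=O)OC)c(OC)c1 | target

**Count and risks**

Total step count: 9. Longest linear sequence: 7 steps (steps 1, 2, 3, 4, 5, 8, 9).

Steps most likely to fail: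

Step 2. The resorcylate, once formed, may consume bromine on its free ring positions faster than 6 loses HBr. In addition, bromide and HBr may demethylate the ester during heating, which would be followed by decarboxylation. The fallback accepts over-bromination and corrects it reductively. Setting out from 5, excess Br2 (about 3.2 equiv) in AcOH at rt to 60 °C should aromatise the ring and brominate both free positions to give methyl 3,5-dibromo-2,4-dihydroxy-6-propylbenzoate F1. Hydrogenolysis of the two aryl C–Br bonds (H2, 10% Pd/C, NaOAc, MeOH, rt) then returns to the route at 7.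

Step 8. Acyl transfer from the doubly ortho-substituted mixed anhydride may be slow, so that trifluoroacetylation of the phenol or acid-promoted loss of the ortho benzyl ether competes. The fallback replaces the acid-mediated mixed-anhydride coupling by a base-mediated acylation with a preformed acyl chloride. Setting out from 13, (COCl)2 with catalytic DMF in CH2Cl2 at 0 °C to rt should give 2,4-bis(benzyloxy)-6-propylbenzoyl chloride F2. This is added to 10 with Et3N and catalytic DMAP in CH2Cl2 at 0 °C to rt, returning to the route at 15.

Step 7. Hydroxide attack at a carbonyl flanked by two ortho substituents may stall, and forcing it risks damage to the benzyl ethers. The fallback breaks the O–CH3 bond instead of the acyl–O bond. Setting out from 11, LiI (5 equiv) in refluxing EtOAc should attack the ester methyl group in an SN2 dealkylation, which does not involve the hindered carbonyl. This gives lithium 2,4-bis(benzyloxy)-6-propylbenzoate F3, and cold dilute HCl returns to the route at 13.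

Further compounds
F1 | step 2 | methyl 3,5-dibromo-2,4-dihydroxy-6-propylbenzoate | CCCc1c(Br)c(O)c(Br)c(O)c1C(=O)OC
F2 | step 8 | 2,4-bis(benzyloxy)-6-propylbenzoyl chloride | CCCc1cc(OCc2ccccc2)cc(OCc2ccccc2)c1C(=O)Cl
F3 | step 7 | lithium 2,4-bis(benzyloxy)-6-propylbenzoate | CCCc1cc(OCc2ccccc2)cc(OCc2ccccc2)c1C(=O)[O-].[Li+]
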